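## Structural features

The target is the vanillate (4-hydroxy-3-methoxybenzoate) of a primary allylic alcohol on a bicyclo[5.3.0]decadiene (hexahydroazulene, daucane-type) core, numbered here C1–C3, C3a, C4–C8, C8a. A cyclopentene (C1, C2, C3, C3a, C8a) and a cycloheptene (C3a, C4–C8, C8a) share the C3a–C8a bond. C8a is a methyl-bearing all-carbon quaternary centre; C3a is sp2 and is joined to the isopropyl-bearing C3 by a tetrasubstituted alkene; the trisubstituted alkene C6=C7 carries the CH2O–acyl group on C6. C8a (R) is the only stereocentre, so no neighbouring centre in the product can relay to it, and whatever controls it must be external or be destroyed afterwards. Fragile points are the allylic ester (ionisable, open to SN2' attack and acyl transfer), the free phenol (nucleophilic, oxidisable) and the tetrasubstituted alkene, which acid can move towards an isopropylidene isomer. The real difficulty is the quaternary carbon at the junction of a seven-membered ring beside the tetrasubstituted alkene, together with the exact placing of two non-conjugated alkenes. The key step exploits three facts: C4, C3a and C8a are the allyl unit of a 1-cyclopentenylmethyl cation; C5–C8 are a 2-substituted butadiene that can already carry the ester on C6; and the C3=C3a alkene is what remains when a cation at C3a loses the C3 proton.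

## Logic of the disconnections

15 to 14: the phenolic O–H is replaced by an O–acetyl bond. The free phenol would compete as a nucleophile towards the allyl cation and the acid chloride. An aryl acetate is electron-withdrawing, tolerates ZnCl2 and is far more labile than the alkyl benzoate. Nothing is gained in skeleton; the gain is that the ester can travel through the union. The forward step must cleave an aryl acetate without touching the allylic benzoate or the alkenes.

14 to 6 and 12 (through 13): the C4–C5 and C8–C8a bonds are cut and a hydrogen is put back on C3. The seven-membered ring falls into a three-carbon allyl cation (C4, C3a, C8a) and a four-carbon diene (C5–C8) that carries the whole aryl ester. The target is split into two halves of similar size, and its one stereocentre is exchanged for a chiral-pool centre at C3 that is erased after use. The forward step must ionise only the activated form of 6, join the least hindered cation terminus to the most nucleophilic diene terminus, close seven rather than six or five, form C8–C8a anti to the isopropyl group, and end by proton loss from C3. To help this, 6 is activated in the flask as 13 with a hindered proton trap, and the aryl ester is kept electron-poor.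

6 to 5: the two C–H bonds of the carbinol carbon are traced to an aldehyde, because the ring-forming condensation delivers that oxidation level. The forward step is a 1,2-reduction of an enal.

5 to 4: the ring C=C of the enal (the later C3a–C8a bond) is cut in the aldol sense. This opens the cyclopentene to an acyclic 1,6-keto aldehyde with one stereocentre. The forward step must use the aldehyde as the enol component and the methyl ketone as the acceptor.

4 to 2: the two carbonyl carbons are rejoined as a C=C of a cyclohexene, which turns the 1,6-dicarbonyl chain into a terpene ring. The forward step must cleave the only alkene cleanly and stop at the aldehyde.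

2 to 1: the isopropyl group is traced to an isopropenyl group, because 1 is the commercial enantiopure terpene. Saturating this alkene first means the cleavage step sees a single C=C. The forward step must reduce the 1,1-disubstituted alkene and spare the trisubstituted one.

12 to 10 and 8 (through 11): the acyl C–O bond of the ester is cut, separating the arene from the five-carbon diene. The forward acylation must avoid acid and heat, since the diene dimerises by Diels–Alder reaction.

10 to 9: the O–acetyl bond is cut, leading to the commercial phenolic acid. The forward step must acetylate the phenol and leave the acid free after work-up.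

8 to 7: the C=CH2 and O–H of the dienol are traced to the methyl group and a C–O bond of a vinyl epoxide, a commercial five-carbon unit. The forward step must be a base-induced elimination and not an SN2 or SN2' opening.

## Other disconnections considered

Alternative 1: The cut removes the C3a–C8a bond and a carbonyl carbon placed at C2 (bonds C1–C2 and C2–C3). This leads to the acyclic (E)-1,8-enyne A1, in which an isopropyl alkyne and an isopropenyl group are linked through the future C4–C8 chain with its silyl-protected hydroxymethyl alkene. Forward, A1 and CO under a monovalent rhodium catalyst made from [Rh(CO)2Cl]2 and a chiral bisphosphine of the BINAP family would give the bicyclic cyclopentenone A2 in a Pauson–Khand-type reaction.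
- In favour: three C–C bonds, both rings, the quaternary centre and the tetrasubstituted alkene arise in one operation, and C8a would be set by the catalyst without any relay. On bonds formed per step and on directness of stereocontrol this alternative is the better.
- Against: a 1,1-disubstituted alkene and a four-atom tether closing a seven-membered ring are both at the limit of this reaction. Enantioselective variants are established for 1,6-enynes, and the skipped diene of A1 invites isomerisation and ene-type cycloisomerisation. A1 needs a linear sequence with a stereodefined trisubstituted alkene. A2 carries a C2 ketone that the target lacks; removing it without moving the C3=C3a alkene is awkward, and desilylation, acylation and phenol deprotection still follow.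
- Comparison: structurally it builds more in one step but ends further from the target, whereas 14 is one step from 15. Mechanistically both key steps lie beyond secure precedent; the organometallic one is free of cation rearrangements (a point in its favour) but needs CO. In step economy the chosen plan is clearly shorter (six steps in its longest line against an estimated twelve or more).

Alternative 2: The cut is the C8–C8a bond, traded for a C4–O bond. The seven-membered ring is opened to the 2-methylidene tetrahydrofuran A4, whose carbinol carbon (future C4) bears the cyclopentenyl group, and A4 comes from lactone A3. Forward, heating A3 with Cp2TiMe2 would methylenate the lactone carbonyl, and A4 would undergo a [3,3] (Claisen) rearrangement in the same pot to the cyclohept-4-enone A5.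
- In favour: a thermal pericyclic step with no reactive cation. It is suprafacial on the allyl part, so the C4–O stereocentre of A3 alone dictates C8a (the (S)-carbinol for the required sense). On reliability of mechanism and predictability of chirality transfer this alternative is the better.
- Against: the new bond ends on a fully substituted alkene carbon, so the rearrangement should be slow and hot. The carbinol configuration of A3 must itself be set next to the ring, for example by addition to 5, so the relay problem is shifted and not removed. A5 has the alkene at C3a=C4, a ketone at C7 and a phenylthiomethyl group at C6. Alkene migration, sulfoxide elimination, 1,2-reduction, allylic transposition with acylation and phenol deprotection would follow.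
- Comparison: structurally it is the equal of the chosen plan in making C8–C8a the strategic bond, but it is not convergent, since the aryl ester comes last. Mechanistically it is better founded. In step economy it is worse (an estimated fourteen or more steps in the longest line).

Alternative 3: The cut takes out the C5–C6 and C8–C8a bonds. C6, C7 and C8 come from the vinylcarbenoid of diazo ester A6; C5, C4, C3a and C8a come from the vinyl group and ring alkene of dienone A7. Forward, a chiral dirhodium tetracarboxylate (divalent rhodium, for example Rh2(DOSP)4, the enantiomer that leads to the (8aR) product being chosen by trial) would cyclopropanate the vinyl group of A7, and the cis-divinylcyclopropane would undergo Cope rearrangement to A8.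
- In favour: it makes the same two bonds as the chosen (4+3) union, but through neutral intermediates and a documented reaction class. The catalyst sets the absolute configuration and the Cope step passes it stereospecifically to C8a. The C6=C7 alkene and the C6 carbon substituent come out in the right place, and both partners are short to make. On precedent and on control of the stereocentre this alternative is the better; in total step count it is about the equal.
- Against: A7 is an electron-poor, cross-conjugated diene for an electrophilic carbenoid. The Cope step must form the quaternary carbon with a cis-methyl group on the reacting alkene. A6 is a thermally labile diazo compound. A8 still lacks the isopropyl group and has a C3 ketone with the alkene at C3a=C4. Conjugate reduction with enol triflate trapping, isopropyl cross-coupling, selective ester reduction, acylation and deprotection would follow, with chemoselectivity between enone and unsaturated ester to be managed.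
- Comparison: the chosen plan wins on convergence (both halves complete before the union, one step after it) and on avoiding diazo chemistry; it loses on certainty. The chemistry of this alternative is therefore used as the fallback to the key step.

Key step: step 8

Remark on the chemistry: positions are numbered as in a hexahydroazulene (isopropyl on C3, oxymethyl on C6, methyl on C8a), the single stereocentre C8a of the SMILES is read as R, and racemic 7 is used because its stereocentre disappears.

## Route

Step 1
Reactants: 1 (S)-limonene
Product: 2 (S)-p-menth-1-ene
Conditions: H2 (1 atm), RhCl(PPh3)3 (1 mol%), toluene, rt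
Reagents that add atoms: none
Why: Chemoselective homogeneous hydrogenation; RhCl(PPh3)3 reduces the unhindered 1,1-disubstituted isopropenyl alkene much faster than the trisubstituted ring alkene, and the stereocentre is untouched. Doing this first leaves a single C=C for the cleavage step.

Step 2
Reactants: 2 (S)-p-menth-1-ene
Product: 4 (3S)-6-oxo-3-(propan-2-yl)heptanal, via secondary ozonide 3 (not isolated)
Conditions: O3, CH2Cl2, −78 °C; then Me2S, −78 °C to rt
Reagents that add atoms: ozone, [O-][O+]=O
Why: Ozonolysis with reductive work-up of the only alkene gives the 1,6-keto aldehyde; the stereocentre is beta to the aldehyde and cannot epimerise.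

Step 3
Reactants: 4 (3S)-6-oxo-3-(propan-2-yl)heptanal
Product: 5 (5R)-2-methyl-5-(propan-2-yl)cyclopent-1-ene-1-carbaldehyde
Conditions: piperidine (0.2 equiv), AcOH (0.2 equiv), toluene, 80 °C
Reagents that add atoms: none
Why: Intramolecular aldol condensation under amine–acid (enamine) catalysis; the aldehyde forms the enamine, which adds to the methyl ketone and dehydrates to the conjugated cyclopentenecarbaldehyde. The stereocentre is not enolisable.

Step 4
Reactants: 5 (5R)-2-methyl-5-(propan-2-yl)cyclopent-1-ene-1-carbaldehyde
Product: 6 [(5R)-2-methyl-5-(propan-2-yl)cyclopent-1-en-1-yl]methanol
Conditions: NaBH4, CeCl3·7H2O, MeOH, 0 °C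
Reagents that add atoms: none
Why: Luche 1,2-reduction of the enal to the allylic alcohol; no new stereocentre is formed.

Step 5
Reactants: 7 2-methyl-2-vinyloxirane (racemic)
Product: 8 2-methylidenebut-3-en-1-ol
Conditions: LiN(iPr)2 (1.2 equiv), Et2O, 0 °C to rt; then H2O; used as a cold ethereal solution with a trace of BHT
Reagents that add atoms: none
Why: Base-promoted isomerisation of an epoxide to an allylic alcohol; the hindered amide removes a methyl proton and the oxirane opens by beta-elimination to the 2-substituted diene alcohol.

Step 6
Reactants: 9 vanillic acid
Product: 10 4-acetoxy-3-methoxybenzoic acid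
Conditions: Ac2O, pyridine, rt; then H2O, dilute HCl
Reagents that add atoms: acetic anhydride, CC(=O)OC(C)=O
Why: O-Acetylation of the phenol; any mixed anhydride formed at the carboxyl group is hydrolysed on aqueous work-up.

Step 7
Reactants: 10 4-acetoxy-3-methoxybenzoic acid; 8 2-methylidenebut-3-en-1-ol
Product: 12 2-methylidenebut-3-en-1-yl 4-acetoxy-3-methoxybenzoate, via acid chloride 11 (not isolated)
Conditions: (COCl)2, DMF (cat.), CH2Cl2, 0 °C to rt, evaporate; then 8, pyridine (2 equiv), CH2Cl2, 0 °C
Reagents that add atoms: none
Why: Acid chloride formation followed by fast base-mediated acylation of the primary alcohol at low temperature, which avoids the acid and heat that would trigger Diels–Alder dimerisation of the diene. The aryl acetate is inert to both stages.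

Step 8
Reactants: 6 [(5R)-2-methyl-5-(propan-2-yl)cyclopent-1-en-1-yl]methanol; 12 2-methylidenebut-3-en-1-yl 4-acetoxy-3-methoxybenzoate
Product: 14 [(8aR)-8a-methyl-3-(propan-2-yl)-1,2,4,5,8,8a-hexahydroazulen-6-yl]methyl 4-acetoxy-3-methoxybenzoate, via allylic trifluoroacetate 13 (not isolated)
Conditions: (CF3CO)2O (1.05 equiv), 2,6-di-tert-butylpyridine (2.2 equiv), CH2Cl2, −40 °C; then 12 (1.5 equiv), ZnCl2 (1 M in Et2O, 1.5 equiv), −78 to −20 °C; aq. NaHCO3
Reagents that add atoms: none
Why: Proposed new method: ZnCl2 should ionise the trifluoroacetate 13 to the cyclopentenylmethyl cation, whose charge is shared by the exocyclic CH2 (future C4) and the methyl-bearing ring carbon (future C8a); the unhindered CH2 end adds to the CH2 on the substituted diene carbon of 12 (future C5), giving a tertiary allyl cation over C6–C8, and the re-formed tetrasubstituted cyclopentene then attacks the primary C8 end through its methyl-bearing carbon, so that the C4–C5 and C8–C8a bonds form in a stepwise cationic (4+3) cycloaddition that ends when the tertiary cation at C3a loses the C3 proton to the hindered pyridine. The closest known reaction type is the (4+3) cycloaddition of 2-alkylallyl cations, made from allylic halides or trifluoroacetates with zinc or silver salts, with 1,3-dienes, together with ZnCl2-promoted stepwise additions of allyl cations to alkenes; neither has been shown for an exocyclic trisubstituted cation joined to an acyclic diene at a fully substituted carbon. One ring is closed, the cycloheptene, by an intermolecular bond followed by a 7-endo cation–alkene closure; the 6-exo closure of the (4+2) mode would have to build a spiro quaternary carbon at C3a beside the isopropyl-bearing carbon and the five-ring (3+2) mode two adjacent quaternary carbons, which is the basis for expecting the seven-membered ring. The only new stereocentre, C8a, is controlled by the isopropyl stereocentre of 6: the two-carbon tether on C3a is held on the ring face away from isopropyl by allylic strain, so C8 is delivered to that face and (R)-6 should give (8aR)-14, after which the controlling centre is erased. The step needs chemoselective ionisation (the trifluoroacetate of a trialkyl-substituted allyl system leaves far more readily than the primary benzoate of 12 or of 14), head-to-tail regioselectivity (least hindered cation terminus to most nucleophilic diene terminus), periselectivity and Zaitsev proton loss; the electron-poor acetylated aryl ester keeps the arene and the ester carbonyl from competing as nucleophiles, and the proton trap suppresses acid-induced diene oligomerisation and alkene migration.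

Step 9
Reactants: 14 [(8aR)-8a-methyl-3-(propan-2-yl)-1,2,4,5,8,8a-hexahydroazulen-6-yl]methyl 4-acetoxy-3-methoxybenzoate
Product: 15 [(8aR)-8a-methyl-3-(propan-2-yl)-1,2,4,5,8,8a-hexahydroazulen-6-yl]methyl 4-hydroxy-3-methoxybenzoate (target)
Conditions: NH4OAc (excess), MeOH–H2O (4:1), rt
Reagents that add atoms: none
Why: Selective solvolysis of an aryl acetate; a phenyl ester is a much better acyl donor than the allylic alkyl benzoate, which is further deactivated once the para-phenol is free, so the near-neutral acetate buffer should cleave only the acetate.

## Compound list

1 | (S)-limonene [(4S)-1-methyl-4-(prop-1-en-2-yl)cyclohex-1-ene] | CC1=CC[C@H](CC1)C(C)=C | starting material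
2 | (S)-p-menth-1-ene [(4S)-1-methyl-4-(propan-2-yl)cyclohex-1-ene] | CC1=CC[C@H](CC1)C(C)C | intermediate
3 | secondary ozonide, (4S)-1-methyl-4-(propan-2-yl)-7,8,9-trioxabicyclo[4.2.1]nonane (both bridge diastereomers) | CC12CC[C@H](C(C)C)CC(OO1)O2 | intermediate (not isolated)
4 | (3S)-6-oxo-3-(propan-2-yl)heptanal | CC(=O)CC[C@@H](CC=O)C(C)C | intermediate
5 | (5R)-2-methyl-5-(propan-2-yl)cyclopent-1-ene-1-carbaldehyde | CC1=C(C=O)[C@@H](C(C)C)CC1 | intermediate
6 | [(5R)-2-methyl-5-(propan-2-yl)cyclopent-1-en-1-yl]methanol | CC1=C(CO)[C@@H](C(C)C)CC1 | intermediate
7 | 2-methyl-2-vinyloxirane (racemic) | CC1(C=C)CO1 | starting material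
8 | 2-methylidenebut-3-en-1-ol | C=CC(=C)CO | intermediate
9 | vanillic acid (4-hydroxy-3-methoxybenzoic acid) | COc1cc(C(=O)O)ccc1O | starting material
10 | 4-acetoxy-3-methoxybenzoic acid | COc1cc(C(=O)O)ccc1OC(C)=O | intermediate
11 | 4-acetoxy-3-methoxybenzoyl chloride | COc1cc(C(Cl)=O)ccc1OC(C)=O | intermediate (not isolated)
12 | 2-methylidenebut-3-en-1-yl 4-acetoxy-3-methoxybenzoate | C=CC(=C)COC(=O)c1ccc(OC(C)=O)c(OC)c1 | intermediate
13 | [(5R)-2-methyl-5-(propan-2-yl)cyclopent-1-en-1-yl]methyl trifluoroacetate | CC1=C(COC(=O)C(F)(F)F)[C@@H](C(C)C)CC1 | intermediate (not isolated)
14 | [(8aR)-8a-methyl-3-(propan-2-yl)-1,2,4,5,8,8a-hexahydroazulen-6-yl]methyl 4-acetoxy-3-methoxybenzoate | COc1cc(C(=O)OCC2=CC[C@@]3(C)CCC(C(C)C)=C3CC2)ccc1OC(C)=O | intermediate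
15 | [(8aR)-8a-methyl-3-(propan-2-yl)-1,2,4,5,8,8a-hexahydroazulen-6-yl]methyl 4-hydroxy-3-methoxybenzoate | COc1cc(C(=O)OCC2=CC[C@@]3(C)CCC(C(C)C)=C3CC2)ccc1O | target

## Step count and least certain steps

Total: 9 steps. Longest linear sequence: 6 steps (steps 1, 2, 3, 4, 8, 9); the diene ester branch (steps 5, 6, 7) joins at step 8.

**Step 8 (key step).** Several processes could divert it.
- The second bond could close in the six-membered (4+2) mode, or not form at all (capture or proton loss after the first bond), because a cation–alkene closure to a seven-membered ring has no intrinsic kinetic advantage.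
- Facial selectivity at C8a could be poor, because the directing isopropyl group is one atom removed from the bond-forming carbon.
- The ester carbonyl could intercept the tertiary allyl cation as an acyloxonium ion, and the diene could oligomerise cationically.
- A change of conditions worth trying first is direct ionisation of 6 in (CF3)2CHOH with a catalytic acid.

The fallback changes the approach and uses a known reaction class; it sets out from 5 and returns at 14. Wittig methylenation of 5 (Ph3P=CH2 from Ph3PCH3Br and KOtBu, THF, 0 °C) would give (3R)-2-ethenyl-1-methyl-3-(propan-2-yl)cyclopent-1-ene F1. Reaction of F1 with freshly prepared methyl 2-diazobut-3-enoate under a chiral dirhodium tetraprolinate would cyclopropanate the unhindered vinyl group to the cis-divinylcyclopropane methyl (1S,2S)-1-ethenyl-2-[(5R)-2-methyl-5-(propan-2-yl)cyclopent-1-en-1-yl]cyclopropane-1-carboxylate F2. The catalyst antipode that delivers the (1S,2S)-cyclopropane is needed; by the usual sense of induction this is expected to be Rh2(S-DOSP)4, to be confirmed on the first run (hexanes, −40 °C to rt). On warming, F2 should undergo Cope rearrangement through the boat transition state to methyl (3R,8aR)-8a-methyl-3-(propan-2-yl)-1,2,3,5,8,8a-hexahydroazulene-6-carboxylate F3. Here C8a is set by the catalyst, and the C3 centre no longer has to direct anything. Acid-catalysed alkene migration (TsOH, toluene, 60 °C) from C3a=C4 to the tetrasubstituted C3=C3a position would give methyl (8aR)-8a-methyl-3-(propan-2-yl)-1,2,4,5,8,8a-hexahydroazulene-6-carboxylate F4. Reduction with iBu2AlH (CH2Cl2, −78 °C) would give [(8aR)-8a-methyl-3-(propan-2-yl)-1,2,4,5,8,8a-hexahydroazulen-6-yl]methanol F5. Acylation of F5 with acid chloride 11 (made from 10 as in step 7; pyridine, CH2Cl2, 0 °C) gives 14.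

**Step 5.** The amide could open the epoxide as a nucleophile (SN2 or SN2') instead of acting as a base, and the volatile dienol could be lost on isolation or by Diels–Alder dimerisation before it is acylated. The fallback masks the diene as a sulfolene; it sets out from 10 and returns at 12, bypassing 8. Radical bromination of commercial 3-methyl-2,5-dihydrothiophene 1,1-dioxide (NBS, radical initiator, PhCF3, 80 °C) gives 3-(bromomethyl)-2,5-dihydrothiophene 1,1-dioxide F6. Alkylation of the carboxylate of 10 with F6 (KHCO3, DMF, rt) gives (1,1-dioxo-2,5-dihydrothiophen-3-yl)methyl 4-acetoxy-3-methoxybenzoate F7. Cheletropic loss of SO2 from F7 (toluene, 110 °C, BHT, dilute) unmasks the diene and gives 12.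

**Step 9.** Acyl transfer at the vanillate ester (loss of the aryl ester from the allylic position) could compete with acetate cleavage, or the acetate cleavage could stall. The fallback rebuilds the ester without any phenol protection; it sets out from 14 (or from a mixture containing it) and returns at 15. LiAlH4 (THF, 0 °C to rt) reduces both esters to [(8aR)-8a-methyl-3-(propan-2-yl)-1,2,4,5,8,8a-hexahydroazulen-6-yl]methanol F8 (identical with F5). Mitsunobu esterification of F8 with vanillic acid 9 (PPh3, DIAD, THF, 0 °C) gives 15 directly, since the carboxyl group is far more acidic than the phenol and is the only site activated.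

## Further compounds

F1 | step 8 | (3R)-2-ethenyl-1-methyl-3-(propan-2-yl)cyclopent-1-ene | CC1=C(C=C)[C@@H](C(C)C)CC1
F2 | step 8 | methyl (1S,2S)-1-ethenyl-2-[(5R)-2-methyl-5-(propan-2-yl)cyclopent-1-en-1-yl]cyclopropane-1-carboxylate | COC(=O)[C@]1(C=C)C[C@H]1C2=C(C)CC[C@@H]2C(C)C
F3 | step 8 | methyl (3R,8aR)-8a-methyl-3-(propan-2-yl)-1,2,3,5,8,8a-hexahydroazulene-6-carboxylate | COC(=O)C1=CC[C@@]2(C)CC[C@H](C(C)C)C2=CC1
F4 | step 8 | methyl (8aR)-8a-methyl-3-(propan-2-yl)-1,2,4,5,8,8a-hexahydroazulene-6-carboxylate | COC(=O)C1=CC[C@@]2(C)CCC(C(C)C)=C2CC1
F5 | step 8 | [(8aR)-8a-methyl-3-(propan-2-yl)-1,2,4,5,8,8a-hexahydroazulen-6-yl]methanol | OCC1=CC[C@@]2(C)CCC(C(C)C)=C2CC1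
F6 | step 5 | 3-(bromomethyl)-2,5-dihydrothiophene 1,1-dioxide | BrCC1=CCS(=O)(=O)C1
F7 | step 5 | (1,1-dioxo-2,5-dihydrothiophen-3-yl)methyl 4-acetoxy-3-methoxybenzoate | COc1cc(C(=O)OCC2=CCS(=O)(=O)C2)ccc1OC(C)=O
F8 | step 9 | [(8aR)-8a-methyl-3-(propan-2-yl)-1,2,4,5,8,8a-hexahydroazulen-6-yl]methanol (identical with F5) | OCC1=CC[C@@]2(C)CCC(C(C)C)=C2CC1
A1 | alternative 1 | tert-butyl(dimethyl){[(2E)-5-methyl-2-(5-methylhex-3-yn-1-yl)hexa-2,5-dien-1-yl]oxy}silane | CC(C)C#CCC/C(CO[Si](C)(C)C(C)(C)C)=C\CC(C)=C
A2 | alternative 1 | (8aS)-6-{[tert-butyl(dimethyl)silyl]oxymethyl}-8a-methyl-3-(propan-2-yl)-4,5,8,8a-tetrahydroazulen-2(1H)-one | CC(C)(C)[Si](C)(C)OCC1=CC[C@@]2(C)CC(=O)C(C(C)C)=C2CC1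
A3 | alternative 2 | (3S,5S)-5-[(5R)-2-methyl-5-(propan-2-yl)cyclopent-1-en-1-yl]-3-[(phenylsulfanyl)methyl]oxolan-2-one | O=C1O[C@@H](C[C@@H]1CSc2ccccc2)C3=C(C)CC[C@@H]3C(C)C
A4 | alternative 2 | (3S,5S)-2-methylidene-5-[(5R)-2-methyl-5-(propan-2-yl)cyclopent-1-en-1-yl]-3-[(phenylsulfanyl)methyl]oxolane | C=C1O[C@@H](C[C@@H]1CSc2ccccc2)C3=C(C)CC[C@@H]3C(C)C
A5 | alternative 2 | (3R,6S,8aR)-8a-methyl-6-[(phenylsulfanyl)methyl]-3-(propan-2-yl)-1,2,3,5,6,8a-hexahydroazulen-7(8H)-one | O=C1C[C@@]2(C)CC[C@H](C(C)C)C2=CC[C@@H]1CSc3ccccc3
A6 | alternative 3 | methyl 2-diazobut-3-enoate | C=CC(=[N+]=[N-])C(=O)OC
A7 | alternative 3 | 3-methyl-2-vinylcyclopent-2-en-1-one | CC1=C(C=C)C(=O)CC1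
A8 | alternative 3 | methyl (8aR)-8a-methyl-3-oxo-1,2,3,5,8,8a-hexahydroazulene-6-carboxylate | COC(=O)C1=CC[C@@]2(C)CCC(=O)C2=CC1
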